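At late times a flask is easiest to read from what has not yet become target. The solid substrate is the one charge, so it is the limiting reagent, and in fractions of it the solid left, starting material, intermediate and target (crystals counted in) add up to one. We call u the fraction that is not yet target.

| flask | solid substrate | temperature | remark | time |
|---|---|---|---|---|
| alpha | 0.053 M | 58 °C | run made earlier |  |
| eta | 0.12 M | 74 °C | run made earlier |  |
| ochre | 0.079 M | 65 °C |  | 2.0 h |
| violet | 0.079 M |  | at 80 °C until 1.0 h, from then on at 50 °C | 2.0 h |
| grey | 0.079 M | 50 °C |  | 2.0 h |
| blue | 0.079 M | 80 °C |  | 2.0 h |

| run | time / min | target / % |
|---|---|---|
| alpha | 8.00 | 0.5 |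
| alpha | 15.0 | 2.3 |
| alpha | 25.0 | 3.1 |
| alpha | 50.0 | 12.1 |
| alpha | 90.0 | 25.4 |
| eta | 5.00 | 1.0 |
| eta | 10.0 | 3.9 |
| eta | 15.0 | 8.8 |
| eta | 30.0 | 31.9 |
| eta | 60.0 | 70.8 |

(readings scatter by 0.5 percentage points)

- for target the crystals are counted in
- as a solid, counted per litre of solution: crystals, solid substrate
- what may be going on: solid substrate <-> starting material; starting material <-> intermediate; crystals <-> target; intermediate -> target
- at the start none of the solid substrate is in solution
- what has only dissolved of solid substrate counts as not reacted

1. which flask leads in amount of target, in percent of the solid substrate charged ("all alike" within 1.5 percentage points) (ochre / violet / grey / blue / all alike)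
2. how much target is there at the end, in percent of the solid substrate charged: ochre
3. how much target is there at the end, in percent of the solid substrate charged: violet
4. how much target is there at the end, in percent of the solid substrate charged: grey
5. how much target is there at the end, in percent of the solid substrate charged: blue

Late in the eta run, u falls from 68.1% at 30.0 min to 29.2% at 60.0 min. Read as an apparent first-order fall, this gives 0.0282 /min, and the last two alpha readings give 0.00410 /min. Both are readings and carry the scatter. The two runs differ in charge as well as in temperature; we assume that the charge does not matter and take the logarithm of this constant as straight in temperature, which is an assumption and a stretch outside the two runs. The late constant, the fraction of u lost per minute at the temperature of the flask, is then 0.0582 /min at 80 °C, 0.00954 /min at 65 °C and 0.00156 /min at 50 °C.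

Running the late line back to u equal to one gives an induction period of 16.4 min in the eta run. Two versions can be solved in the head. In the first, this delay stays the same at every temperature. In the second, it stretches as the constant shrinks. The second version would give alpha a delay of 113 min, longer than its 90.0 min of readings, while the alpha line itself gives 18.6 min. So we expect the real flasks between the versions and nearer the first.

For grey, the first version gives 15.0%, and the second gives no target, its delay of 296 min outlasting the 2.0 h. For violet, the versions give 92.8% and 95.6%. The first version gives ochre 62.8% and blue 99.8%. Blue should lead, with a larger constant in its second hour than violet has in its own.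

The forecast also names blue, with 72% for ochre, 90% for violet, 11% for grey and 97% for blue, which puts ochre above our figure and grey below it, and it warns that the runs “confound concentration with temperature”.

The flasks give 65.7% for ochre, 95.1% for violet, 10.4% for grey and 99.8% for blue, so blue leads.

    solid substrate ⇌ starting material, rate k1*(cs1 - [starting material]) while solid is left; crystals form when [starting material] > cs1 (solubility = 0.0710 M, k = 0.00230 /s)
    starting material ⇌ intermediate (K = 0.340, k = 7.40 × 10⁻⁵ /s, Ea = 100 kJ/mol, ΔH = 13.0 kJ/mol)
    crystals ⇌ target, rate k3*(cs3 - [target]) while solid is left; crystals form when [target] > cs3 (solubility = 28.0 mM, k = 0.00820 /s)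
    intermediate → target (k = 1.40 × 10⁻⁴ /s, Ea = 113 kJ/mol)
    (constants at 50 °C)

Ochre stands above our figure. In violet, u is 5.37% at the change, the sum of starting material and intermediate, with 0% solid substrate. The cold constant carries that to 4.89% at the end, and the flask holds 4.88%. The neighbouring flask is violet read at 50 min, still at 80 °C, before the change. Going back from the change with the late constant, we multiply u by 1.79, which gives 9.61%, so target at 90.4%. That neighbouring flask holds 90.5% target, with 7.68% starting material and 1.80% intermediate.

All runs were computed on assumed constants; scatter was added.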